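The numbers are those of an exercise.

The charge was small, 0.082 M of starting material against 0.0779 M of coupling partner, and I had to say how much target it holds after 25 h at two temperatures.

    starting material + coupling partner → target (k1 = 0.0167 /M/min, Ea1 = 82.0 kJ/mol)
    starting material + rival reagent → side product (k2 = 0.0397 /M/min, Ea2 = 69.0 kJ/mol)
    target → over-reaction product (k3 = 1.63 × 10⁻⁴ /min, Ea3 = 123 kJ/mol)
    solid rival reagent ⇌ rival reagent, rate k4*(cs4 - [rival reagent]) while solid is left; crystals form when [rival reagent] > cs4 (cs4 = 9.1 mM, k4 = 0.00299 /min)
    (constants at 60 °C)

- south-west: starting material 0.082 M; coupling partner 0.0779 M; solid rival reagent 0.123 M; temperature 90 °C; time 25 h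
- south: starting material 0.082 M; coupling partner 0.0779 M; solid rival reagent 0.123 M; temperature 60 °C; time 25 h

- as a solid, counted per litre of solution: solid rival reagent
- at 60 °C the constants are as listed, elsewhere as the activation energies make them
- at the start none of the solid rival reagent is in solution

- which flask leads in amount of target, in percent of the starting material charged ("all alike" within 1.5 percentage points) (south-west / south / all alike)
- how much target is there at the end, in percent of the starting material charged: south-west
- how much target is there at the end, in percent of the starting material charged: south

Target is made and then lost, so I counted lifetimes spent, n: the over-reaction constant times the run time, which for south was 0.245. Heating from 60 °C to 90 °C sped coupling by 12 and over-reaction by 39, so over-reaction gained more, and I set up this table, taking coupling time as one over the coupling constant times the starting material charge.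

| Flask | Coupling time | Target lifetime | n |
|---|---|---|---|
| south-west | 1.05 h | 2.61 h | 9.58 |
| south | 12.2 h | 102 h | 0.245 |

Reading the first two columns, I saw coupling run ahead of over-reaction in south-west and in south, so target appeared in both flasks. The last column parted them: the south-west run lasted ten times the target lifetime, the south run a quarter of it.

For south, I took the two charges as equal and left the rival reagent out, so I estimated that coupling turned 67.3% of the starting material. Multiplying by exp(−n), 78.3%, as if the target had been made at the start, gave an estimate of 52.7%. For south-west, exp(−n) was 0.00691%, and I went no further than calling the amount a trace, so I put south ahead.

The forecast also chose south, with 0.12% (0.04% to 0.5%) for south-west and 50% (45% to 55%) for south, holding that at the higher temperature target is “formed within a few hundred minutes and then almost entirely destroyed”. It put a number on south-west where I had none.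

The simulation gave 0.141% in south-west and 52.0% in south, so south led.

At the end of the run, [target] / ([target] + [over-reaction product]) read 84.6% in south against an exp(−n) of 78.3%, and 0.161% in south-west against 0.00691%. South read later, at 2.5 d, had spent n = 0.587, so exp(−n) was 55.6%, and it held 45.5% target beside 26.6% over-reaction product, a share of 63.1%.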